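**Plan**

- Retrosynthesis: with ring C numbered C1 (to ring B), C2 (OH), C3 (Br), C4 (OH), C5 (to ring D), C6 (OH), the ten O-alkyl bonds and the C3–Br bond are cut first. Ring C is then cut at C5–C6, C3–C4 and C1–C6 into a 3-ethoxy-4-arylcyclobutenone (C6, C1, C2, C3, with rings B and A already on C1) and an aryl silyloxyalkyne (C5 with ring D, C4). The ring A–ring B bond is cut last.
- Enabling feature: on ring C the oxygens at C2, C4 and C6 alternate with the aryl-bearing C1 and C5 and the single open position C3. A vinylketene O=C(6)=C(3)H–C(2)(OEt)=C(1)H–Ar and a polarised alkyne Ar–C(5)≡C(4)–OSi give exactly this pattern on benzannulation.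
- Forward: rings A, B and D are bought as phloroglucinol trimethyl ethers. Rings A and B are joined by Suzuki coupling, the four-membered ring is built on the ring B acetic acid, and ring C is then formed between rings B and D. Desilylation, bromination of the only C–H of ring C and global dealkylation finish the synthesis.
- Stereochemistry: the target has no stereocentre; the racemic C4 of the cyclobutenone becomes an aromatic carbon in the key step.

Key step: step 6

Assumption: the target is drawn without stereodescriptors, so the biaryl axes are taken as not configurationally defined; only the ring B–ring C axis joins two unsymmetrical rings and it is expected to be racemic or freely rotating throughout.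

**Route**

Step 1
Reactants: 1 2,4,6-trimethoxybenzaldehyde
Product: 2 2-ethynyl-1,3,5-trimethoxybenzene
Conditions: dimethyl (1-diazo-2-oxopropyl)phosphonate, K2CO3, MeOH, rt
Reagents that add atoms: dimethyl (1-diazo-2-oxopropyl)phosphonate, COP(=O)(OC)C(=[N+]=[N-])C(C)=O
Why: Ohira–Bestmann homologation: methanolysis of the reagent gives the diazomethylphosphonate anion, which adds to the non-enolisable aldehyde and, after loss of phosphate and N2, leaves the terminal alkyne under conditions mild enough for the electron-rich arene.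

Step 2
Reactants: 2 2-ethynyl-1,3,5-trimethoxybenzene
Product: 5 triisopropyl{[(2,4,6-trimethoxyphenyl)ethynyl]oxy}silane, via lithium acetylide 3 (not isolated), via lithium ynolate 4 (not isolated)
Conditions: LiN(SiMe3)2 (2.2 equiv), t-BuOOH (1.0 equiv), THF, −78 → 0 °C; then i-Pr3SiOTf, −78 → 0 °C
Reagents that add atoms: tert-butyl hydroperoxide, CC(C)(C)OO; triisopropylsilyl trifluoromethanesulfonate, CC(C)[Si](C(C)C)(C(C)C)OS(=O)(=O)C(F)(F)F
Why: Oxidation of a lithium acetylide by lithium tert-butyl peroxide to the lithium ynolate, followed by O-silylation with the bulky silyl triflate, is an established route to triisopropylsilyloxyalkynes, and the oxygen transfer occurs at the alkyne terminus, remote from the two ortho-methoxy groups.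

Step 3
Reactants: 6 (2,4,6-trimethoxyphenyl)acetic acid
Product: 7 (3-bromo-2,4,6-trimethoxyphenyl)acetic acid
Conditions: NBS (1.0 equiv), MeCN, 0 °C
Reagents that add atoms: N-bromosuccinimide, O=C1CCC(=O)N1Br
Why: Electrophilic aromatic bromination with NBS takes place at one of the two equivalent ring positions flanked by two methoxy groups, as with 1,3,5-trimethoxybenzene, and one equivalent at 0 °C should stop at the monobromide because the halogen lowers the reactivity of the ring.

Step 4
Reactants: 7 (3-bromo-2,4,6-trimethoxyphenyl)acetic acid; 8 (2,4,6-trimethoxyphenyl)boronic acid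
Product: 9 (2,2',4,4',6,6'-hexamethoxy-[1,1'-biphenyl]-3-yl)acetic acid
Conditions: 8 (2 equiv), Pd(OAc)2 (5 mol %), SPhos (10 mol %), K3PO4, toluene/H2O, 90 °C; then aq. HCl
Reagents that add atoms: none
Why: Suzuki–Miyaura coupling with the zerovalent palladium–SPhos catalyst formed from palladium diacetate is an established way to tetra-ortho-substituted biaryls; an excess of 8 compensates for protodeboronation and the carboxylate is a spectator.

Step 5
Reactants: 9 (2,2',4,4',6,6'-hexamethoxy-[1,1'-biphenyl]-3-yl)acetic acid; 10 ethoxyacetylene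
Product: 13 3-ethoxy-4-(2,2',4,4',6,6'-hexamethoxy-[1,1'-biphenyl]-3-yl)cyclobut-2-en-1-one (racemic), via acid chloride 11 (not isolated), via arylketene 12 (not isolated)
Conditions: 1-chloro-N,N,2-trimethylprop-1-en-1-amine (1.0 equiv), CH2Cl2, 0 °C → rt; then ethoxyacetylene (5 equiv), Et3N (slow addition), 0 °C → rt
Reagents that add atoms: none
Why: The α-chloroenamine converts the acid into its chloride under neutral conditions that spare the acylation-prone trimethoxyarene rings, Et3N dehydrochlorinates the chloride to the arylketene, and the known ketene–alkoxyalkyne [2+2] cycloaddition joins the ketene carbonyl carbon to the unsubstituted alkyne carbon, giving the 3-ethoxy-4-arylcyclobutenone with its single stereocentre (C4) racemic, which is of no consequence.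

Step 6
Reactants: 13 3-ethoxy-4-(2,2',4,4',6,6'-hexamethoxy-[1,1'-biphenyl]-3-yl)cyclobut-2-en-1-one; 5 triisopropyl{[(2,4,6-trimethoxyphenyl)ethynyl]oxy}silane
Product: 17 3-ethoxy-2-(2,2',4,4',6,6'-hexamethoxy-[1,1'-biphenyl]-3-yl)-6-(2,4,6-trimethoxyphenyl)-5-(triisopropylsilyloxy)phenol, via vinylketene 14 (not isolated), via vinylcyclobutenone 15 (not isolated), via dienylketene 16 (not isolated)
Conditions: 5 (1.5 equiv), toluene, 80 → 110 °C, sealed tube, argon
Reagents that add atoms: none
Why: Thermal conrotatory 4π opening of 13 gives vinylketene 14, whose ketene C=C adds to silyloxyalkyne 5 in a [2+2] cycloaddition to give the 4-vinylcyclobutenone 15; a second 4π opening to dienylketene 16, 6π electrocyclisation and tautomerisation then deliver the phenol. The closest known reaction is the Danheiser benzannulation of cyclobutenones with triisopropylsilyloxyalkynes to resorcinol monosilyl ethers. Ring C is closed by the disrotatory 6π electrocyclisation of the dienylketene, which re-forms C1–C6 after the intermolecular cycloaddition has made C5–C6 and C3–C4. No stereocentre remains in the product: the racemic C4 of 13 becomes the aromatic carbon C1, and the transient stereocentres of 15 and of the cyclohexadienone are lost on aromatisation. The step needs regiocontrol in the ketene–alkyne cycloaddition, which the polarised silyloxyalkyne secures because its aryl-bearing carbon is the nucleophile and bonds to the ketene carbonyl carbon, placing OH at C6, the silyloxy group at C4 and the aryl groups at C1 and C5. It also needs the vinylketene to live until it is trapped: the two ortho-methoxy groups of ring B block 6π closure of the aryl vinylketene onto its own arene (the naphthol pathway of 4-arylcyclobutenones), and the excess of 5 limits O-acylation of the product by 14.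

Step 7
Reactants: 17 3-ethoxy-2-(2,2',4,4',6,6'-hexamethoxy-[1,1'-biphenyl]-3-yl)-6-(2,4,6-trimethoxyphenyl)-5-(triisopropylsilyloxy)phenol
Product: 18 5-ethoxy-4-(2,2',4,4',6,6'-hexamethoxy-[1,1'-biphenyl]-3-yl)-2-(2,4,6-trimethoxyphenyl)benzene-1,3-diol
Conditions: n-Bu4NF, AcOH, THF, 0 °C, argon
Reagents that add atoms: none
Why: Fluoride-mediated cleavage of the aryl triisopropylsilyl ether, driven by the Si–F bond, with AcOH buffering the electron-rich phenoxide; the alkyl aryl ethers are inert.

Step 8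
Reactants: 18 5-ethoxy-4-(2,2',4,4',6,6'-hexamethoxy-[1,1'-biphenyl]-3-yl)-2-(2,4,6-trimethoxyphenyl)benzene-1,3-diol
Product: 19 4-bromo-5-ethoxy-6-(2,2',4,4',6,6'-hexamethoxy-[1,1'-biphenyl]-3-yl)-2-(2,4,6-trimethoxyphenyl)benzene-1,3-diol
Conditions: NBS (1.0 equiv), i-Pr2NH (10 mol %), CH2Cl2, −78 °C
Reagents that add atoms: N-bromosuccinimide, O=C1CCC(=O)N1Br
Why: Electrophilic aromatic bromination with NBS under amine catalysis is a known phenol-selective protocol: the single C–H of ring C lies ortho to the C4 hydroxyl and the C2 ethoxy group and para to the C6 hydroxyl, so this free resorcinol ring should react at −78 °C well before the five C–H positions of the methyl-ether rings A, B and D.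

Step 9
Reactants: 19 4-bromo-5-ethoxy-6-(2,2',4,4',6,6'-hexamethoxy-[1,1'-biphenyl]-3-yl)-2-(2,4,6-trimethoxyphenyl)benzene-1,3-diol
Product: 20 CNP0203036.0, 5''-bromo-[1,1':3',1'':3'',1'''-quaterphenyl]-2,2',2'',2''',4,4',4'',4''',6,6',6'',6'''-dodecol
Conditions: BBr3 (excess), CH2Cl2, −78 °C → rt; then H2O, 0 °C
Reagents that add atoms: none
Why: BBr3-mediated cleavage of aryl methyl and ethyl ethers (boron coordination to oxygen, then bromide attack at the alkyl carbon) is the standard way to polyphenols from their alkyl ethers and leaves the aryl bromide and the biaryl bonds intact; a cold aqueous quench limits acid-promoted bromine migration.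

**Compound list**

1 | 2,4,6-trimethoxybenzaldehyde | COc1cc(OC)c(C=O)c(OC)c1 | starting material
2 | 2-ethynyl-1,3,5-trimethoxybenzene | COc1cc(OC)c(C#C)c(OC)c1 | intermediate
3 | lithium (2,4,6-trimethoxyphenyl)acetylide | [Li]C#Cc1c(OC)cc(OC)cc1OC | intermediate
4 | lithium 2-(2,4,6-trimethoxyphenyl)ethynolate | [Li+].[O-]C#Cc1c(OC)cc(OC)cc1OC | intermediate
5 | triisopropyl{[(2,4,6-trimethoxyphenyl)ethynyl]oxy}silane | COc1cc(OC)c(C#CO[Si](C(C)C)(C(C)C)C(C)C)c(OC)c1 | intermediate
6 | (2,4,6-trimethoxyphenyl)acetic acid | COc1cc(OC)c(CC(=O)O)c(OC)c1 | starting material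
7 | (3-bromo-2,4,6-trimethoxyphenyl)acetic acid | COc1cc(OC)c(CC(=O)O)c(OC)c1Br | intermediate
8 | (2,4,6-trimethoxyphenyl)boronic acid | COc1cc(OC)c(B(O)O)c(OC)c1 | starting material
9 | (2,2',4,4',6,6'-hexamethoxy-[1,1'-biphenyl]-3-yl)acetic acid | COc1cc(OC)c(-c2c(OC)cc(OC)c(CC(=O)O)c2OC)c(OC)c1 | intermediate
10 | ethoxyacetylene | C#COCC | starting material
11 | (2,2',4,4',6,6'-hexamethoxy-[1,1'-biphenyl]-3-yl)acetyl chloride | COc1cc(OC)c(-c2c(OC)cc(OC)c(CC(=O)Cl)c2OC)c(OC)c1 | intermediate
12 | (2,2',4,4',6,6'-hexamethoxy-[1,1'-biphenyl]-3-yl)ketene | COc1cc(OC)c(-c2c(OC)cc(OC)c(C=C=O)c2OC)c(OC)c1 | intermediate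
13 | 3-ethoxy-4-(2,2',4,4',6,6'-hexamethoxy-[1,1'-biphenyl]-3-yl)cyclobut-2-en-1-one (racemic) | CCOC1=CC(=O)C1c1c(OC)cc(OC)c(-c2c(OC)cc(OC)cc2OC)c1OC | intermediate
14 | (3Z)-3-ethoxy-4-(2,2',4,4',6,6'-hexamethoxy-[1,1'-biphenyl]-3-yl)buta-1,3-dien-1-one (geometry expected from outward rotation of the aryl group) | O=C=C/C(OCC)=C/c1c(OC)cc(OC)c(-c2c(OC)cc(OC)cc2OC)c1OC | intermediate
15 | 4-[(Z)-1-ethoxy-2-(2,2',4,4',6,6'-hexamethoxy-[1,1'-biphenyl]-3-yl)ethenyl]-2-(2,4,6-trimethoxyphenyl)-3-(triisopropylsilyloxy)cyclobut-2-en-1-one (racemic) | O=C1C(c2c(OC)cc(OC)cc2OC)=C(O[Si](C(C)C)(C(C)C)C(C)C)C1/C(OCC)=C/c1c(OC)cc(OC)c(-c2c(OC)cc(OC)cc2OC)c1OC | intermediate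
16 | (3E,5Z)-5-ethoxy-6-(2,2',4,4',6,6'-hexamethoxy-[1,1'-biphenyl]-3-yl)-2-(2,4,6-trimethoxyphenyl)-3-(triisopropylsilyloxy)hexa-1,3,5-trien-1-one | O=C=C(c1c(OC)cc(OC)cc1OC)/C(O[Si](C(C)C)(C(C)C)C(C)C)=C\C(OCC)=C\c1c(OC)cc(OC)c(-c2c(OC)cc(OC)cc2OC)c1OC | intermediate
17 | 3-ethoxy-2-(2,2',4,4',6,6'-hexamethoxy-[1,1'-biphenyl]-3-yl)-6-(2,4,6-trimethoxyphenyl)-5-(triisopropylsilyloxy)phenol | CCOc1cc(O[Si](C(C)C)(C(C)C)C(C)C)c(-c2c(OC)cc(OC)cc2OC)c(O)c1-c1c(OC)cc(OC)c(-c2c(OC)cc(OC)cc2OC)c1OC | intermediate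
18 | 5-ethoxy-4-(2,2',4,4',6,6'-hexamethoxy-[1,1'-biphenyl]-3-yl)-2-(2,4,6-trimethoxyphenyl)benzene-1,3-diol | CCOc1cc(O)c(-c2c(OC)cc(OC)cc2OC)c(O)c1-c1c(OC)cc(OC)c(-c2c(OC)cc(OC)cc2OC)c1OC | intermediate
19 | 4-bromo-5-ethoxy-6-(2,2',4,4',6,6'-hexamethoxy-[1,1'-biphenyl]-3-yl)-2-(2,4,6-trimethoxyphenyl)benzene-1,3-diol | CCOc1c(Br)c(O)c(-c2c(OC)cc(OC)cc2OC)c(O)c1-c1c(OC)cc(OC)c(-c2c(OC)cc(OC)cc2OC)c1OC | intermediate
20 | CNP0203036.0, 5''-bromo-[1,1':3',1'':3'',1'''-quaterphenyl]-2,2',2'',2''',4,4',4'',4''',6,6',6'',6'''-dodecol | Oc1cc(O)c(-c2c(O)cc(O)c(-c3c(O)c(Br)c(O)c(-c4c(O)cc(O)cc4O)c3O)c2O)c(O)c1 | target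

**Step count and risks**

Total step count: 9. Longest linear sequence: 7 steps (6 → 7 → 9 → 13 → 17 → 18 → 19 → 20); the alkyne branch (1 → 2 → 5) joins at step 6.

Steps most likely to fail:

1. Step 6 (benzannulation). The donor-stabilised cyclobutenone may open only at temperatures at which the silyloxyalkyne rearranges by 1,3-silyl shift, or capture of the vinylketene by the di-ortho-substituted alkyne may be slower than ketene oligomerisation and O-acylation of the product. The fallback gives up the annulation and builds the aryl–ring C bonds by cross-coupling on a ring C that already carries the bromine; it sets out from 8 and comes back to the route at 20. Two equivalents of 8 are coupled with commercial 1,3,5-tribromo-2,4,6-trimethoxybenzene (Pd(OAc)2, SPhos, K3PO4, toluene/H2O, 100 °C) to give 2-bromo-1,3,5-trimethoxy-4,6-bis(2,4,6-trimethoxyphenyl)benzene F1, the third and most hindered bromide being left in place. N-Iodosuccinimide (1 equiv, MeCN) iodinates one of the four equivalent C–H positions of the two flanking rings, which by symmetry all lead to 2-bromo-4-(3-iodo-2,4,6-trimethoxyphenyl)-1,3,5-trimethoxy-6-(2,4,6-trimethoxyphenyl)benzene F2. Suzuki–Miyaura coupling of the aryl iodide with a further equivalent of 8, chemoselective over the hexasubstituted aryl bromide, gives the dodecamethyl ether of the target F3, and BBr3 as in step 9 gives 20.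

2. Step 8 (bromination). Site selectivity may be lost through electrophilic attack on one of the five C–H positions of the methoxylated rings A, B and D, or through overbromination. The fallback replaces electrophilic substitution by directed ortho-metalation; it sets out from 18 and comes back at 19. NaH and N,N-diethylcarbamoyl chloride (THF, 0 → 50 °C) convert 18 into 5-ethoxy-4-(2,2',4,4',6,6'-hexamethoxy-[1,1'-biphenyl]-3-yl)-2-(2,4,6-trimethoxyphenyl)-1,3-phenylene bis(diethylcarbamate) F4. s-BuLi/TMEDA (THF, −78 °C) removes the only ring proton ortho to a carbamate, the C3–H of ring C, to give the aryllithium F5. Quenching with 1,2-dibromo-1,1,2,2-tetrachloroethane gives the bromo bis(diethylcarbamate) F6, and KOH in refluxing aqueous EtOH under argon cleaves both carbamates to return 19.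

3. Step 4 (biaryl coupling). Protodeboronation of the 2,6-dimethoxy-substituted boronic acid in the aqueous base may outrun transmetalation to the hindered arylpalladium bromide. The fallback uses a preformed organozinc nucleophile under anhydrous conditions; it sets out from 7 and comes back at 9. Esterification of 7 (MeOH, cat. H2SO4) gives methyl (3-bromo-2,4,6-trimethoxyphenyl)acetate F7. Commercial (2,4,6-trimethoxyphenyl)magnesium bromide and ZnCl2 in THF give (2,4,6-trimethoxyphenyl)zinc chloride F8, which is coupled with F7 under Negishi conditions (Pd2(dba)3, RuPhos, THF, 70 °C; zerovalent palladium) to give methyl (2,2',4,4',6,6'-hexamethoxy-[1,1'-biphenyl]-3-yl)acetate F9. LiOH in THF/H2O then returns 9.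

**Further compounds**

F1 | step 6 | 2-bromo-1,3,5-trimethoxy-4,6-bis(2,4,6-trimethoxyphenyl)benzene | COc1cc(OC)c(-c2c(OC)c(Br)c(OC)c(-c3c(OC)cc(OC)cc3OC)c2OC)c(OC)c1
F2 | step 6 | 2-bromo-4-(3-iodo-2,4,6-trimethoxyphenyl)-1,3,5-trimethoxy-6-(2,4,6-trimethoxyphenyl)benzene | COc1cc(OC)c(-c2c(OC)c(Br)c(OC)c(-c3c(OC)cc(OC)c(I)c3OC)c2OC)c(OC)c1
F3 | step 6 | 5''-bromo-2,2',2'',2''',4,4',4'',4''',6,6',6'',6'''-dodecamethoxy-1,1':3',1'':3'',1'''-quaterphenyl | COc1cc(OC)c(-c2c(OC)cc(OC)c(-c3c(OC)c(Br)c(OC)c(-c4c(OC)cc(OC)cc4OC)c3OC)c2OC)c(OC)c1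
F4 | step 8 | 5-ethoxy-4-(2,2',4,4',6,6'-hexamethoxy-[1,1'-biphenyl]-3-yl)-2-(2,4,6-trimethoxyphenyl)-1,3-phenylene bis(diethylcarbamate) | CCOc1cc(OC(=O)N(CC)CC)c(-c2c(OC)cc(OC)cc2OC)c(OC(=O)N(CC)CC)c1-c1c(OC)cc(OC)c(-c2c(OC)cc(OC)cc2OC)c1OC
F5 | step 8 | ring C C3-lithio derivative of F4 | CCOc1c([Li])c(OC(=O)N(CC)CC)c(-c2c(OC)cc(OC)cc2OC)c(OC(=O)N(CC)CC)c1-c1c(OC)cc(OC)c(-c2c(OC)cc(OC)cc2OC)c1OC
F6 | step 8 | 4-bromo-5-ethoxy-6-(2,2',4,4',6,6'-hexamethoxy-[1,1'-biphenyl]-3-yl)-2-(2,4,6-trimethoxyphenyl)-1,3-phenylene bis(diethylcarbamate) | CCOc1c(Br)c(OC(=O)N(CC)CC)c(-c2c(OC)cc(OC)cc2OC)c(OC(=O)N(CC)CC)c1-c1c(OC)cc(OC)c(-c2c(OC)cc(OC)cc2OC)c1OC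
F7 | step 4 | methyl (3-bromo-2,4,6-trimethoxyphenyl)acetate | COC(=O)Cc1c(OC)cc(OC)c(Br)c1OC
F8 | step 4 | (2,4,6-trimethoxyphenyl)zinc chloride | COc1cc(OC)c([Zn]Cl)c(OC)c1
F9 | step 4 | methyl (2,2',4,4',6,6'-hexamethoxy-[1,1'-biphenyl]-3-yl)acetate | COC(=O)Cc1c(OC)cc(OC)c(-c2c(OC)cc(OC)cc2OC)c1OC
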